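**Assumption:** the target is the all-trans (2R,3S,4S,5R) tetrahydrofuran with a free 4-OH on the syringyl ring. (R)-But-3-en-2-ol is taken as a commercial, inexpensive chiral building block.

## Retrosynthetic overview
1. Target 13 comes from hydrogenolysis of the two primary benzyl ethers of the all-trans 2,5-diaryl-THF 12.
2. THF 12 comes from Friedel–Crafts C-arylation of the oxocarbenium ion of lactol 11. Lactol 11 comes from the lactone 10, whose 3,4,5-trimethoxyphenyl group is made from syringol by O-methylation after a Friedel–Crafts C-arylation of lactol-lactone 7.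
3. The five-membered oxygen ring is formed as lactol-lactone 7, by ozonolysis of acid 6 followed by lactolization.
4. Acid 6 comes from an Ireland–Claisen [3,3]-sigmatropic rearrangement of ester 5. This sets the C8–C8′ bond and both CH2OBn-bearing stereocenters by chirality transfer from the carbinol of (R)-but-3-en-2-ol (1).

## Route

**Step 1**
Reactants: 1 (R)-but-3-en-2-ol (3 equiv); 2 allyl benzyl ether
Product: 3 (2R,3E)-5-(benzyloxy)pent-3-en-2-ol
Conditions: Grubbs II (5 mol %), CH2Cl2, 40 °C
Reagents that add atoms: none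
Why: Olefin cross-metathesis gives the E-1,2-disubstituted alkene and leaves the carbinol stereocenter, the only chiral-pool center, untouched.

**Step 2**
Reactants: 3; 4 3-(benzyloxy)propanoic acid
Product: 5 (2R,3E)-5-(benzyloxy)pent-3-en-2-yl 3-(benzyloxy)propanoate
Conditions: EDC·HCl, DMAP (cat.), CH2Cl2, 0 °C → rt
Reagents that add atoms: none
Why: Steglich esterification of a secondary allylic alcohol with no change at the stereocenter.

**Step 3**
Reactants: 5
Product: 6 (2S,3S,4E)-2,3-bis[(benzyloxy)methyl]hex-4-enoic acid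
Conditions: LDA, TMSCl (added in situ), THF/DMPU 4:1, −78 °C → rt; then 1 M HCl
Reagents that add atoms: none (the silyl ester is hydrolysed)
Why: Ireland–Claisen [3,3] rearrangement. DMPU gives the Z-enolate, so the silyl ketene acetal and the E-alkene both place their substituents equatorial in the chair transition state. The (R)-carbinol, with its methyl equatorial, fixes the face, which gives the syn (2S,3S) pair. The carbinol center is erased as it becomes the propenyl alkene.

**Step 4**
Reactants: 6
Product: 7 (3S,4S)-3,4-bis[(benzyloxy)methyl]-5-hydroxyoxolan-2-one (C5 epimers; ring–chain tautomer of the aldehyde-acid)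
Conditions: O3, CH2Cl2, −78 °C; then Me2S, −78 °C → rt
Reagents that add atoms: ozone, [O-][O+]=O (its oxygen ends up as the aldehyde/lactol oxygen)
Why: Reductive ozonolysis works chemoselectively because no aryl rings are present yet. The resulting aldehyde closes onto the CO2H (lactolization) to give the five-membered lactol-lactone, and C3 and C4 are untouched.

**Step 5**
Reactants: 7; 8 2,6-dimethoxyphenol (1.5 equiv)
Product: 9 (3S,4S,5R)-3,4-bis[(benzyloxy)methyl]-5-(4-hydroxy-3,5-dimethoxyphenyl)oxolan-2-one
Conditions: BF3·OEt2 (2 equiv), CH2Cl2, −20 °C → rt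
Reagents that add atoms: none
Why: Friedel–Crafts C-arylation of the acyloxocarbenium ion. Syringol attacks through its para carbon, anti to the neighbouring CH2OBn, giving the 4,5-trans lactone and setting C5 as R.

**Step 6**
Reactants: 9
Product: 10 (3S,4S,5R)-3,4-bis[(benzyloxy)methyl]-5-(3,4,5-trimethoxyphenyl)oxolan-2-one
Conditions: MeI (3 equiv), K2CO3 (3 equiv), DMF, rt
Reagents that add atoms: iodomethane, CI
Why: Williamson-type SN2 methylation turns the syringyl group into the 3,4,5-trimethoxyphenyl group. The lactone α-center already sits trans to C4, its thermodynamically preferred arrangement.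

**Step 7**
Reactants: 10
Product: 11 (3S,4S,5R)-3,4-bis[(benzyloxy)methyl]-5-(3,4,5-trimethoxyphenyl)oxolan-2-ol (C2 epimers)
Conditions: DIBAL-H (1.1 equiv), CH2Cl2, −78 °C
Reagents that add atoms: none (hydride only)
Why: Partial lactone reduction stops at the lactol because the tetrahedral aluminate is stable at −78 °C. The benzyl and aryl methyl ethers survive, and no stereocenter is affected.

**Step 8**
Reactants: 11; 8 (2 equiv)
Product: 12 4-[(2R,3S,4S,5R)-3,4-bis[(benzyloxy)methyl]-5-(3,4,5-trimethoxyphenyl)oxolan-2-yl]-2,6-dimethoxyphenol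
Conditions: BF3·OEt2 (2 equiv), CH2Cl2, −78 → 0 °C
Reagents that add atoms: none
Why: Friedel–Crafts C-arylation of the THF oxocarbenium ion. Para attack of syringol anti to the C3 CH2OBn sets C2 as R and gives the all-trans ring, which is also the thermodynamically preferred isomer.

**Step 9**
Reactants: 12
Product: 13 target, 4-[(2R,3S,4S,5R)-3,4-bis(hydroxymethyl)-5-(3,4,5-trimethoxyphenyl)oxolan-2-yl]-2,6-dimethoxyphenol
Conditions: H2 (1 atm), Pd(OH)2/C, EtOAc/MeOH, rt
Reagents that add atoms: none (H2 only)
Why: Hydrogenolysis removes both primary benzyl ethers as toluene. The aryl methyl ethers, the phenol and the ring stereocenters are unaffected.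

## Compound list
1 | (R)-but-3-en-2-ol | C[C@@H](O)C=C | starting material
2 | allyl benzyl ether | C=CCOCc1ccccc1 | starting material
3 | (2R,3E)-5-(benzyloxy)pent-3-en-2-ol | C[C@@H](O)/C=C/COCc1ccccc1 | intermediate
4 | 3-(benzyloxy)propanoic acid | OC(=O)CCOCc1ccccc1 | starting material
5 | (2R,3E)-5-(benzyloxy)pent-3-en-2-yl 3-(benzyloxy)propanoate | C[C@@H](OC(=O)CCOCc1ccccc1)/C=C/COCc1ccccc1 | intermediate
6 | (2S,3S,4E)-2,3-bis[(benzyloxy)methyl]hex-4-enoic acid | OC(=O)[C@H](COCc1ccccc1)[C@@H](COCc1ccccc1)/C=C/C | intermediate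
7 | (3S,4S)-3,4-bis[(benzyloxy)methyl]-5-hydroxyoxolan-2-one (C5 epimers) | OC1OC(=O)[C@H](COCc2ccccc2)[C@H]1COCc1ccccc1 | intermediate
8 | 2,6-dimethoxyphenol | COc1cccc(OC)c1O | starting material
9 | (3S,4S,5R)-3,4-bis[(benzyloxy)methyl]-5-(4-hydroxy-3,5-dimethoxyphenyl)oxolan-2-one | COc1cc([C@@H]2OC(=O)[C@H](COCc3ccccc3)[C@H]2COCc2ccccc2)cc(OC)c1O | intermediate
10 | (3S,4S,5R)-3,4-bis[(benzyloxy)methyl]-5-(3,4,5-trimethoxyphenyl)oxolan-2-one | COc1cc([C@@H]2OC(=O)[C@H](COCc3ccccc3)[C@H]2COCc2ccccc2)cc(OC)c1OC | intermediate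
11 | (3S,4S,5R)-3,4-bis[(benzyloxy)methyl]-5-(3,4,5-trimethoxyphenyl)oxolan-2-ol (C2 epimers) | COc1cc([C@@H]2OC(O)[C@H](COCc3ccccc3)[C@H]2COCc2ccccc2)cc(OC)c1OC | intermediate
12 | 4-[(2R,3S,4S,5R)-3,4-bis[(benzyloxy)methyl]-5-(3,4,5-trimethoxyphenyl)oxolan-2-yl]-2,6-dimethoxyphenol | COc1cc([C@@H]2O[C@@H](c3cc(OC)c(OC)c(OC)c3)[C@H](COCc3ccccc3)[C@H]2COCc2ccccc2)cc(OC)c1O | intermediate
13 | 4-[(2R,3S,4S,5R)-3,4-bis(hydroxymethyl)-5-(3,4,5-trimethoxyphenyl)oxolan-2-yl]-2,6-dimethoxyphenol | COc1cc([C@@H]2O[C@@H](c3cc(OC)c(OC)c(OC)c3)[C@H](CO)[C@H]2CO)cc(OC)c1O | target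

**Total steps:** 9. **Longest linear sequence:** 9 (1 → 3 → 5 → 6 → 7 → 9 → 10 → 11 → 12 → 13).

## Three steps most likely to fail
1. **Step 3, Ireland–Claisen.** The β-benzyloxy ester enolate can undergo E1cB elimination, and the syn selectivity depends on enolate geometry.
   Fallback: run a Johnson–Claisen (MeC(OEt)3, EtCO2H, 140 °C) on 3 to set only the C8′ center. Then ozonolyse, hydrolyse to the C3-unsubstituted lactol-lactone, do the Friedel–Crafts arylation and methylation as in steps 5–6, and install the C8 CH2OBn by LDA/BnOCH2Cl alkylation of the 4,5-trans lactone, anti to the C4 substituent.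
2. **Step 5, Friedel–Crafts on the lactol-lactone.** The acyloxocarbenium ion is poorly reactive, and the phenol can give over-alkylation and low trans selectivity.
   Fallback: make the methyl ester of 6 and ozonolyse it. Add 3,4,5-trimethoxyphenylmagnesium bromide to the aldehyde at −78 °C, lactonize on workup, and equilibrate the benzylic C5 center with TsOH in toluene to the 4,5-trans lactone 10. This also removes the methylation step.
3. **Step 8, second Friedel–Crafts.** Benzylic ionization at C5 can scramble stereochemistry or give ring-opened by-products, and the 2,5-trans selectivity may be modest.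
   Fallback: lithiate 4-(benzyloxy)-3,5-dimethoxybromobenzene and add it to lactone 10 to give the lactol. Reduce this with Et3SiH/BF3·OEt2, then use the H2/Pd(OH)2 step to remove all three benzyl groups.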